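Remarks. Locants follow the onocerane skeleton: C1–C10 for rings A and B of one half, C11 and C12 for the bridge, primed locants for the second half (C9' is also C13, C8' is also C14). α and β refer to the usual steroid-type drawing. The sense of induction of (S)-BINAP in step 3 and of (S)-t-Bu-PHOX in step 7 is assigned by analogy with cyclohex-2-enone and with the allyl enol carbonate of 2-methylcyclohexanone; if either proves opposite on these substrates, the antipodal ligand is to be used.

## Analysis of the target

α-Onocerin is a C2-symmetric C30 seco-triterpenoid: two identical trans-fused decalins (rings A and B, rings A' and B') joined only by the C11–C12 ethylene bridge between C9 and C9'. Each half carries four stereocentres: C3 (S, equatorial β-hydroxyl), C5 (α-hydrogen), C9 (α-hydrogen, bridge β and equatorial) and the quaternary C10 (β-methyl). Within one half these centres are tied together by the rigid trans-decalin, but the two halves communicate only through a flexible two-carbon chain. The homochiral relationship between the halves therefore cannot be relayed and must be imposed on each half by absolute control. The sensitive groups are the two 1,1-disubstituted exocyclic alkenes at C8 and C8', which migrate or cyclise under acid, and the two secondary alcohols next to the C4 gem-dimethyl groups. The main difficulty is the pair of quaternary C10 centres, each flanked by the stereocentres C5 and C9, and the fact that every operation has to succeed twice, since any error appears as a diastereomer. The strategy rests on the position of C10 in ring B: it lies between C5 and the bridge-bearing C9. With C5 as a ketone, a regiodefined C5–C10 enolate of a preformed ring B can be allylated at C10, and the allyl group supplies C1–C3 of ring A while the C9 side chain directs the approach.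

## Retrosynthetic reasoning

The two C8=CH2 bonds of 24 are cut first, leading back to the diketone diol 23. These alkenes are the only acid-sensitive groups, so a double Wittig methylenation as the last step keeps them out of all other chemistry. In 23, C9 is α to a ketone, but the required configuration (bridge equatorial) is the thermodynamically preferred one.

The C8 carbonyls of 23 are traced back to the dimethyl ketals of 22, and the C3 alcohols of 22 to the C3 ketones of 21. The ketal distinguishes C8 from the C5 and C3 carbonyls that are used earlier. Reducing C3 while C8 is still masked avoids competition between two ketones, and a 4,4-dimethyl-3-ketone is reduced reliably to the equatorial alcohol.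

In 21 one C4–CH3 bond and the C5–H bond of each half are cut, giving the bis(enone) 19. The forward reaction, a dissolving-metal reduction with trapping of the enolate by a methylating agent, sets the trans ring fusion and completes the gem-dimethyl group in one operation.

The C4–C5 double bonds of 19 are cut by a retro-aldol condensation to the tetraketone 18, whose 3-oxopentyl chains are simplified through carbinol 17, aldehyde 16 and alcohol 15 back to the allyl groups of 13. The C3–C4 bond is cut there because plain allyl is the fragment that the key reaction transfers with the best selectivity; the allyl terminus then only has to be oxidised and ethylated.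

The C10–C1 and C10'–C1' bonds of 13 are cut next, giving the bis(allyl enol carbonate) 11. This is the central disconnection. C10 is the only quaternary stereocentre of each half, and cutting here turns it into the α-carbon of the C5 ketone and reduces ring A to a three-carbon unit, while ring B stays intact as a simple cyclohexanone. Cutting C10–C5 or C10–C9 instead would open ring B and lose the C8/C9 functionality. The forward reaction has to form two quaternary centres of the same absolute configuration at two sites that do not sense each other, so it must be controlled by a catalyst, helped by the neighbouring C9 centre.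

The carbonate C–O bonds of 11 are cut to the bis(silyl enol ether) 8 and the chloroformate 9, and 8 is traced to the bis(ketone) 7. The forward steps must deliver the tetrasubstituted C5–C10 enolate and not its C5–C6 isomer. This is why a thermodynamic silyl enol ether is made first and converted without equilibration.

The C9–C11 and C9'–C12 bonds of 7 (through its unsaturated precursor 6) are cut to two molecules of the achiral enone 3 and the two-carbon linchpin 4. C9 is β to the C5 carbonyl, so conjugate addition has the natural polarity, and a twofold enantioselective addition creates both C9 centres and the whole bridge in one step.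

Enone 3 is a half-reduced quinone monoketal. Its 1,4-oxygen pattern at C5 and C8 is that of a hydroquinone, so it is traced through dienone 2 to the phenol 1, with the C10 methyl already in place.

## Alternatives that were turned down

Alternative 1: The bonds C8–C9 and C13–C14 are cut, so that both B rings and a temporary ring C come from one transannular Diels–Alder reaction. In the forward sense the 14-membered dienyne A1, in which the C8≡C14 alkyne faces the (E,E)-C9=C11–C12=C13 diene across the ring, would be heated to give the pentacyclic 8(14),11-diene A2. Hydrogenation of C11=C12, oxidative cleavage of C8=C14 to the two C8 ketones and double methylenation would follow.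
- For: three rings and two hard bonds arise in one thermal step without reagents. In ring-forming economy this plan is clearly stronger than the chosen one.
- Against: the cycloaddition sets neither quaternary centre, so both ring A units with C5 and C10 must be made enantioselectively beforehand and then joined twice. A linear alkyne and an s-cis E,E-diene in a 14-membered ring are strained, and the dienophile is unactivated. Suprafacial addition places H9 and H13 on the same face of ring C, whereas two homochiral halves need them on opposite faces; A2 therefore carries one of these centres wrongly and depends on later epimerisation next to the freed ketone. Two carbon–carbon bonds are built only to be cleaved.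
- Comparison: the chosen route creates each stereocentre once under catalyst control and spends no bond on a sacrificial ring. It pays with a longer annulation sequence for rings A.

Alternative 2: The bonds C1–C10 and C4–C5 of both A rings are cut in a Diels–Alder sense. In the forward step a Lewis acid would combine two molecules of the silyloxydiene A4 with the bis(enone) A3 to give the 1,4-diketone A5, which carries both A rings as silyl enol ethers.
- For: both quaternary C10 centres, the C4 gem-dimethyl groups and the C3 oxygens arrive together, and the E geometry of each enone encodes the trans relationship of H5 and the C10 methyl. In convergence and in steps spent on ring A this plan is stronger than the chosen one, which needs six steps from allyl group to 4,4-dimethyl ketone.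
- Against: A4 has a fully substituted diene terminus with a cis methyl and reaches the s-cis conformation poorly. The C4–C5 bond joins a carbon that becomes quaternary to a carbon next to the other quaternary centre, and a trisubstituted acyclic enone is a weak dienophile, so a stepwise Mukaiyama–Michael path with loss of stereospecificity is likely. Absolute control at two independent sites would rest on a chiral Lewis acid bound to a chelating 1,4-diketone, for which there is little basis. Rings B would still have to be closed between the ester carbon C8 and C9, which is a ketone carbon in A5, so two electrophilic carbons must be joined and the C9 centres are not yet present.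
- Comparison: the chosen strategy has ring B from the start with C8 and C9 in place, and it forms C10 by a reaction whose enantiocontrol on this enolate type is established.

Alternative 3: The bonds C6–C7 and C6'–C7' are cut. In the forward step the bis(dianion) of the linchpin A6 would be alkylated at both terminal methyl carbons by the ring A allylic bromide A7 to give the bis(β-keto ester) A8. Acid-promoted cyclisation of each β-keto ester onto the C5=C10 alkene, removal of the ester groups and methylenation would follow.
- For: the linchpin is cheap and symmetric, the bridge is present from the start, C3 comes from enantiopure A7, and the sequence is short. In step economy and convergence this plan is clearly stronger.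
- Against: the key alkylation forms no ring and no stereocentre. It needs fourfold deprotonation of A6 and substitution on a hindered allylic bromide that is prone to SN2' attack and elimination. C5, C9 and C10 of both halves would all be set afterwards in two cationic cyclisations, steered only by the remote C3 silyl ether and run under acid that endangers that ether. Diastereomer mixtures from two independent halves are to be expected.
- Comparison: the chosen strategy assigns each centre to a controlled step: C9 to an enantioselective conjugate addition, C10 to a ligand-controlled allylation reinforced by C9, and C5 to a reduction with well-understood trans selectivity.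

Key step: step 7

## Route

Step 1
Reactants: 1 4-methoxy-2-methylphenol
Product: 2 4,4-dimethoxy-2-methylcyclohexa-2,5-dien-1-one
Conditions: PhI(OAc)2 (1.1 equiv), MeOH, 0 °C to rt
Reagents that add atoms: methanol, CO
Why: Oxidative dearomatisation of a para-alkoxyphenol with the hypervalent iodine oxidant PhI(OAc)2; methanol adds at the methoxy-bearing para carbon and should give the quinone monoketal, a reaction of broad precedent for 4-methoxyphenols. No stereocentre is formed.

Step 2
Reactants: 2 4,4-dimethoxy-2-methylcyclohexa-2,5-dien-1-one
Product: 3 4,4-dimethoxy-2-methylcyclohex-2-en-1-one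
Conditions: H2 (1 atm), RhCl(PPh3)3 (5 mol%), toluene, rt, stopped after one equivalent of H2
Reagents that add atoms: none
Why: Homogeneous hydrogenation with RhCl(PPh3)3 is strongly sensitive to alkene substitution, so the cis-disubstituted C6=C7 bond should be saturated well before the trisubstituted, methyl-bearing C9=C10 bond. The neutral aprotic medium avoids loss of methanol and rearomatisation.

Step 3
Reactants: 3 4,4-dimethoxy-2-methylcyclohex-2-en-1-one (2.4 equiv); 4 (E)-1,2-bis(pinacolboryl)ethene
Product: 6 (E)-1,2-bis[(1R)-6,6-dimethoxy-2-methyl-3-oxocyclohexyl]ethene, via monoadduct alkenylboronate 5 (not isolated)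
Conditions: [Rh(cod)Cl]2 (3 mol%), (S)-BINAP (7 mol%), aq KOH (cat.), 1,4-dioxane/H2O 10:1, 60 °C
Reagents that add atoms: none
Why: Twofold rhodium-catalysed asymmetric conjugate addition of an alkenylboronate to a cyclic enone (Hayashi–Miyaura reaction): transmetallation gives an alkenylrhodium that inserts the enone at C9, and hydrolysis of the rhodium enolate frees the catalyst. Both C9 centres are set by the ligand, (S)-BINAP being expected to give R at each; because the two additions are independent, most of the minor-enantiomer error should end up in a separable meso-type diastereomer. C10 is protonated without control, which does not matter since it is planarised in step 5, and the E geometry of 4 keeps rhodium and boron anti and so excludes syn β-boryl elimination.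

Step 4
Reactants: 6 (E)-1,2-bis[(1R)-6,6-dimethoxy-2-methyl-3-oxocyclohexyl]ethene
Product: 7 1,2-bis[(1R)-6,6-dimethoxy-2-methyl-3-oxocyclohexyl]ethane
Conditions: H2 (1 atm), Pd/C (10%), EtOAc, rt
Reagents that add atoms: none
Why: Heterogeneous hydrogenation of the only C=C bond; ketones and dimethyl ketals are inert under neutral conditions in ethyl acetate, and C9 is not affected.

Step 5
Reactants: 7 1,2-bis[(1R)-6,6-dimethoxy-2-methyl-3-oxocyclohexyl]ethane
Product: 8 1,2-bis[(1R)-6,6-dimethoxy-2-methyl-3-(trimethylsilyloxy)cyclohex-2-en-1-yl]ethane
Conditions: i-Pr2NMgBr (from EtMgBr and i-Pr2NH), Et2O, rt; then Me3SiCl, Et3N, HMPA, rt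
Reagents that add atoms: chlorotrimethylsilane, C[Si](C)(C)Cl
Why: Thermodynamic enol silylation: the bromomagnesium enolates equilibrate by proton transfer to the more substituted C5–C10 enolates and are silylated in situ, which planarises both C10 centres. Basic conditions are chosen because iodide- or triflate-based silylating systems would attack the dimethyl ketals.

Step 6
Reactants: 8 1,2-bis[(1R)-6,6-dimethoxy-2-methyl-3-(trimethylsilyloxy)cyclohex-2-en-1-yl]ethane; 9 allyl chloroformate (2.4 equiv)
Product: 11 1,2-bis[(1R)-3-(allyloxycarbonyloxy)-6,6-dimethoxy-2-methylcyclohex-2-en-1-yl]ethane, via dilithium bis(enolate) 10 (not isolated)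
Conditions: MeLi (2.1 equiv), THF, 0 °C; then 9, −78 °C to rt
Reagents that add atoms: none
Why: Methyllithium cleaves the silyl enol ethers to regiodefined lithium enolates without equilibration, and the hard chloroformate acylates these hindered tetrasubstituted enolates on oxygen. This is the standard preparation of allyl enol carbonates.

Step 7
Reactants: 11 1,2-bis[(1R)-3-(allyloxycarbonyloxy)-6,6-dimethoxy-2-methylcyclohex-2-en-1-yl]ethane
Product: 13 1,2-bis[(1R,2R)-2-allyl-6,6-dimethoxy-2-methyl-3-oxocyclohexyl]ethane, via monoallylated monocarbonate 12 (not isolated)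
Conditions: Pd2(dba)3 (5 mol%), (S)-t-Bu-PHOX (12.5 mol%), THF, 25 °C
Reagents that add atoms: none
Why: Zerovalent palladium bound to the phosphinooxazoline adds oxidatively to each allyl carbonate, and loss of CO2 leaves an allylpalladium enolate whose enolate is fixed between C5 and C10, because it forms under neutral aprotic conditions with no base or proton source that could move it to C6. Bond formation between C10 and the allyl terminus C1 then occurs within the coordination sphere of palladium and regenerates the catalyst, and the same cycle runs a second time on intermediate 12. The closest known reaction type is the palladium-catalysed decarboxylative asymmetric allylic alkylation of allyl enol carbonates of 2-alkylcyclohexanones (enantioselective Tsuji allylation) with t-Bu-PHOX, which has also been run twofold on substrates with two enolate precursors. No ring is closed; two skeletal bonds (C10–C1 and C10'–C1') and two quaternary stereocentres are formed. Each new centre is controlled by two elements acting in the same sense: the (S)-ligand, which with the parent 2-methylcyclohexanone carbonate gives the spatial arrangement that corresponds to 10R here, and the C9 side chain, which is pseudoaxial in the enolate to avoid A(1,2) strain with the C10 methyl and shields the β face, so that allyl enters anti to it. The step needs regioselectivity (C10, not C6), secured by the structure of the enol carbonate; chemoselectivity, secured by masking C8 as a ketal so that only the C5 enolate exists; and facial selectivity at two independent sites, for which the matched pairing is relied on, any leakage appearing as a diastereomer and not as the enantiomer.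

Step 8
Reactants: 13 1,2-bis[(1R,2R)-2-allyl-6,6-dimethoxy-2-methyl-3-oxocyclohexyl]ethane
Product: 15 1,2-bis[(1R,2R)-2-(3-hydroxypropyl)-6,6-dimethoxy-2-methyl-3-oxocyclohexyl]ethane, via bis(catechol alkylboronate) 14 (not isolated)
Conditions: catecholborane (3 equiv), RhCl(PPh3)3 (3 mol%), THF, 0 °C to rt; then NaOH, H2O2, H2O, 0 °C
Reagents that add atoms: hydrogen peroxide, OO
Why: Rhodium-catalysed hydroboration with catecholborane is chemoselective for a terminal alkene in the presence of a ketone and gives the primary (anti-Markovnikov) boronate, which alkaline peroxide oxidises to the primary alcohol. The C5 ketones, shielded by quaternary C10, and the ketals should survive; the hydroxy ketone may sit partly as its cyclic hemiketal, which does not affect step 9.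

Step 9
Reactants: 15 1,2-bis[(1R,2R)-2-(3-hydroxypropyl)-6,6-dimethoxy-2-methyl-3-oxocyclohexyl]ethane
Product: 16 1,2-bis[(1R,2R)-6,6-dimethoxy-2-methyl-3-oxo-2-(3-oxopropyl)cyclohexyl]ethane
Conditions: Dess–Martin periodinane (2.6 equiv), pyridine, CH2Cl2, 0 °C to rt
Reagents that add atoms: none
Why: Dess–Martin oxidation of primary alcohols to aldehydes under pyridine-buffered, non-aqueous conditions, which spare the ketals and cannot affect the quaternary C10 or the C9 centre.

Step 10
Reactants: 16 1,2-bis[(1R,2R)-6,6-dimethoxy-2-methyl-3-oxo-2-(3-oxopropyl)cyclohexyl]ethane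
Product: 17 1,2-bis[(1R,2R)-2-(3-hydroxypentyl)-6,6-dimethoxy-2-methyl-3-oxocyclohexyl]ethane (carbinol epimers)
Conditions: EtMgBr (2.3 equiv), THF, −78 °C; then aq NH4Cl
Reagents that add atoms: ethylmagnesium bromide, CC[Mg]Br
Why: Grignard addition; at −78 °C the unhindered aldehydes should react far faster than the C5 ketones, which are shielded by the adjacent quaternary carbon. The new carbinol centres form without control and are removed in step 11.

Step 11
Reactants: 17 1,2-bis[(1R,2R)-2-(3-hydroxypentyl)-6,6-dimethoxy-2-methyl-3-oxocyclohexyl]ethane
Product: 18 1,2-bis[(1R,2R)-6,6-dimethoxy-2-methyl-3-oxo-2-(3-oxopentyl)cyclohexyl]ethane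
Conditions: Dess–Martin periodinane (2.6 equiv), pyridine, CH2Cl2, rt
Reagents that add atoms: none
Why: Dess–Martin oxidation of the secondary alcohols gives the 1,5-diketones, that is the 3-oxopentyl chains needed for annulation.

Step 12
Reactants: 18 1,2-bis[(1R,2R)-6,6-dimethoxy-2-methyl-3-oxo-2-(3-oxopentyl)cyclohexyl]ethane
Product: 19 1,2-bis[(1R,8aR)-2,2-dimethoxy-5,8a-dimethyl-6-oxo-1,2,3,4,6,7,8,8a-octahydronaphthalen-1-yl]ethane
Conditions: KOH, MeOH, 60 °C
Reagents that add atoms: none
Why: Intramolecular aldol condensation, the second stage of a Robinson annulation: the C4 enolate of each ethyl ketone attacks the C5 ketone in a 6-(enolendo)-exo-trig closure, and dehydration gives the tetrasubstituted C4=C5 enone of ring A. C10 is quaternary and C9 is not α to a carbonyl, so no stereocentre can be lost, and the ketals are stable to base.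

Step 13
Reactants: 19 1,2-bis[(1R,8aR)-2,2-dimethoxy-5,8a-dimethyl-6-oxo-1,2,3,4,6,7,8,8a-octahydronaphthalen-1-yl]ethane
Product: 21 1,2-bis[(1R,4aR,8aS)-2,2-dimethoxy-5,5,8a-trimethyl-6-oxodecahydronaphthalen-1-yl]ethane, via dilithium bis(enolate) 20 (not isolated)
Conditions: Li, NH3(l), THF, t-BuOH (2.0 equiv), −78 to −33 °C; then MeI (excess), −78 °C to rt
Reagents that add atoms: iodomethane, CI
Why: Dissolving-metal reduction of each enone (Birch-type conditions) with one equivalent of tert-butanol per enone gives the trans-fused C3–C4 lithium enolate, C5 being protonated axially on the α face opposite to the C10 methyl. The enolate is then alkylated at C4 by iodomethane (reductive alkylation), which completes the gem-dimethyl group; the ketals are inert to lithium in ammonia.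

Step 14
Reactants: 21 1,2-bis[(1R,4aR,8aS)-2,2-dimethoxy-5,5,8a-trimethyl-6-oxodecahydronaphthalen-1-yl]ethane
Product: 22 1,2-bis[(1R,4aR,6S,8aS)-6-hydroxy-2,2-dimethoxy-5,5,8a-trimethyldecahydronaphthalen-1-yl]ethane
Conditions: NaBH4, MeOH/THF, 0 °C
Reagents that add atoms: none
Why: Borohydride reduction of the 4,4-dimethyl-3-ketones; hydride approaches from the α face, away from the axial 4β- and 10β-methyl groups, and should give the equatorial 3β (3S) alcohols.

Step 15
Reactants: 22 1,2-bis[(1R,4aR,6S,8aS)-6-hydroxy-2,2-dimethoxy-5,5,8a-trimethyldecahydronaphthalen-1-yl]ethane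
Product: 23 1,2-bis[(1R,4aR,6S,8aS)-6-hydroxy-5,5,8a-trimethyl-2-oxodecahydronaphthalen-1-yl]ethane
Conditions: 1 M HCl, THF, rt
Reagents that add atoms: water, O
Why: Acid-catalysed hydrolysis of the dimethyl ketals. C9 becomes enolisable but already has the thermodynamically preferred configuration with the bridge equatorial, so any epimerisation is self-correcting.

Step 16
Reactants: 23 1,2-bis[(1R,4aR,6S,8aS)-6-hydroxy-5,5,8a-trimethyl-2-oxodecahydronaphthalen-1-yl]ethane
Product: 24 α-onocerin
Conditions: Ph3PCH3Br (8 equiv), KOt-Bu (8 equiv), toluene, 90 °C
Reagents that add atoms: methyltriphenylphosphonium bromide, C[P+](c1ccccc1)(c1ccccc1)c1ccccc1.[Br-]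
Why: Twofold Wittig methylenation of the hindered C8 ketones with excess ylide at elevated temperature; the free hydroxyls only consume base, and C9, should it enolise, returns to the equatorial configuration.

## Compound list

1 | 4-methoxy-2-methylphenol | COc1ccc(O)c(C)c1 | starting material
2 | 4,4-dimethoxy-2-methylcyclohexa-2,5-dien-1-one | O=C1C(C)=CC(OC)(OC)C=C1 | intermediate
3 | 4,4-dimethoxy-2-methylcyclohex-2-en-1-one | O=C1C(C)=CC(OC)(OC)CC1 | intermediate
4 | (E)-1,2-bis(4,4,5,5-tetramethyl-1,3,2-dioxaborolan-2-yl)ethene | CC1(C)OB(/C=C/B2OC(C)(C)C(C)(C)O2)OC1(C)C | starting material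
5 | (3R)-4,4-dimethoxy-2-methyl-3-[(E)-2-(pinacolboryl)vinyl]cyclohexan-1-one, C2 epimers, not isolated | O=C1C(C)[C@@H](/C=C/B2OC(C)(C)C(C)(C)O2)C(OC)(OC)CC1 | intermediate
6 | (E)-1,2-bis[(1R)-6,6-dimethoxy-2-methyl-3-oxocyclohexyl]ethene, epimeric at the methyl-bearing carbons (C10, C10') | O=C1C(C)[C@@H](/C=C/[C@@H]2C(C)C(=O)CCC2(OC)OC)C(OC)(OC)CC1 | intermediate
7 | 1,2-bis[(1R)-6,6-dimethoxy-2-methyl-3-oxocyclohexyl]ethane, epimeric at C10 and C10' | O=C1C(C)[C@@H](CC[C@@H]2C(C)C(=O)CCC2(OC)OC)C(OC)(OC)CC1 | intermediate
8 | 1,2-bis[(1R)-6,6-dimethoxy-2-methyl-3-(trimethylsilyloxy)cyclohex-2-en-1-yl]ethane | C[Si](C)(C)OC1=C(C)[C@@H](CC[C@@H]2C(C)=C(O[Si](C)(C)C)CCC2(OC)OC)C(OC)(OC)CC1 | intermediate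
9 | allyl chloroformate | C=CCOC(Cl)=O | starting material
10 | dilithium bis(C5–C10 enolate) of 7, not isolated | [Li]OC1=C(C)[C@@H](CC[C@@H]2C(C)=C(O[Li])CCC2(OC)OC)C(OC)(OC)CC1 | intermediate
11 | 1,2-bis[(1R)-3-(allyloxycarbonyloxy)-6,6-dimethoxy-2-methylcyclohex-2-en-1-yl]ethane | C=CCOC(=O)OC1=C(C)[C@@H](CC[C@@H]2C(C)=C(OC(=O)OCC=C)CCC2(OC)OC)C(OC)(OC)CC1 | intermediate
12 | monoallylated monocarbonate (one half as in 13, the other as in 11), not isolated | C=CC[C@]1(C)[C@@H](CC[C@@H]2C(C)=C(OC(=O)OCC=C)CCC2(OC)OC)C(OC)(OC)CCC1=O | intermediate
13 | 1,2-bis[(1R,2R)-2-allyl-6,6-dimethoxy-2-methyl-3-oxocyclohexyl]ethane (allyl trans to the bridge, methyl cis to it) | C=CC[C@]1(C)[C@@H](CC[C@@H]2[C@@](C)(CC=C)C(=O)CCC2(OC)OC)C(OC)(OC)CCC1=O | intermediate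
14 | bis(catechol alkylboronate) of 13, not isolated | c1ccc2c(c1)OB(O2)CCC[C@]1(C)[C@@H](CC[C@@H]2[C@@](C)(CCCB3Oc4ccccc4O3)C(=O)CCC2(OC)OC)C(OC)(OC)CCC1=O | intermediate
15 | 1,2-bis[(1R,2R)-2-(3-hydroxypropyl)-6,6-dimethoxy-2-methyl-3-oxocyclohexyl]ethane | OCCC[C@]1(C)[C@@H](CC[C@@H]2[C@@](C)(CCCO)C(=O)CCC2(OC)OC)C(OC)(OC)CCC1=O | intermediate
16 | 1,2-bis[(1R,2R)-6,6-dimethoxy-2-methyl-3-oxo-2-(3-oxopropyl)cyclohexyl]ethane | O=CCC[C@]1(C)[C@@H](CC[C@@H]2[C@@](C)(CCC=O)C(=O)CCC2(OC)OC)C(OC)(OC)CCC1=O | intermediate
17 | 1,2-bis[(1R,2R)-2-(3-hydroxypentyl)-6,6-dimethoxy-2-methyl-3-oxocyclohexyl]ethane, carbinol epimers | CCC(O)CC[C@]1(C)[C@@H](CC[C@@H]2[C@@](C)(CCC(O)CC)C(=O)CCC2(OC)OC)C(OC)(OC)CCC1=O | intermediate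
18 | 1,2-bis[(1R,2R)-6,6-dimethoxy-2-methyl-3-oxo-2-(3-oxopentyl)cyclohexyl]ethane | CCC(=O)CC[C@]1(C)[C@@H](CC[C@@H]2[C@@](C)(CCC(=O)CC)C(=O)CCC2(OC)OC)C(OC)(OC)CCC1=O | intermediate
19 | 1,2-bis[(1R,8aR)-2,2-dimethoxy-5,8a-dimethyl-6-oxo-1,2,3,4,6,7,8,8a-octahydronaphthalen-1-yl]ethane (9α-H, 10β-methyl) | COC1(OC)CCC2=C(C)C(=O)CC[C@]2(C)[C@H]1CC[C@H]1C(OC)(OC)CCC2=C(C)C(=O)CC[C@]12C | intermediate
20 | dilithium bis(C3–C4 enolate), 5α-H, trans-fused, not isolated | COC1(OC)CC[C@H]2C(C)=C(O[Li])CC[C@]2(C)[C@H]1CC[C@H]1C(OC)(OC)CC[C@H]2C(C)=C(O[Li])CC[C@]12C | intermediate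
21 | 1,2-bis[(1R,4aR,8aS)-2,2-dimethoxy-5,5,8a-trimethyl-6-oxodecahydronaphthalen-1-yl]ethane (5α-H, 9α-H, 10β-methyl) | COC1(OC)CC[C@H]2C(C)(C)C(=O)CC[C@]2(C)[C@H]1CC[C@H]1C(OC)(OC)CC[C@H]2C(C)(C)C(=O)CC[C@]12C | intermediate
22 | 1,2-bis[(1R,4aR,6S,8aS)-6-hydroxy-2,2-dimethoxy-5,5,8a-trimethyldecahydronaphthalen-1-yl]ethane (3β-OH) | COC1(OC)CC[C@H]2C(C)(C)[C@@H](O)CC[C@]2(C)[C@H]1CC[C@H]1C(OC)(OC)CC[C@H]2C(C)(C)[C@@H](O)CC[C@]12C | intermediate
23 | 1,2-bis[(1R,4aR,6S,8aS)-6-hydroxy-5,5,8a-trimethyl-2-oxodecahydronaphthalen-1-yl]ethane | O=C1CC[C@H]2C(C)(C)[C@@H](O)CC[C@]2(C)[C@H]1CC[C@H]1C(=O)CC[C@H]2C(C)(C)[C@@H](O)CC[C@]12C | intermediate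
24 | α-onocerin | C=C1CC[C@H]2C(C)(C)[C@@H](O)CC[C@]2(C)[C@H]1CC[C@H]1C(=C)CC[C@H]2C(C)(C)[C@@H](O)CC[C@]12C | target

## Step count and least certain steps

Total step count: 16. Longest linear sequence: 16 steps (1 to 24); the route is linear and bidirectional from step 3 onwards.

Step 7 (key step). Most likely to go wrong: insufficient facial selectivity at one of the two C10 centres. Catalyst control for this enolate class is good but not perfect and must hold twice, so a C10-epimeric diastereomer is the expected contaminant. Competing enolate protonation (loss of an allyl unit) is the second risk if traces of water are present. Fallback: give up catalyst control and rely on the substrate alone. Setting out from 8, methyllithium gives the dilithium bis(enolate) 10 as in step 6, and this is C-alkylated directly with allyl bromide (THF/HMPA, −78 °C). The pseudoaxial C9 side chain directs the electrophile to the opposite face, a well-known preference for 2-methyl-3-substituted cyclohexanone enolates. This returns to the route at 13 and makes no new compound.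

Step 3. Most likely to go wrong: chain termination after the first addition, by protodeboronation of the remaining alkenylboron end or by a slow second insertion into the hindered α-methyl, γ,γ-dialkoxy enone, so that the process stops at a mono-adduct. Fallback: build the bridge from two one-carbon-extended halves. Setting out from 3, the same rhodium/(S)-BINAP catalysis with potassium vinyltrifluoroborate should give (3R)-4,4-dimethoxy-2-methyl-3-vinylcyclohexan-1-one F1. F1 is homodimerised by alkene metathesis (second-generation Hoveyda–Grubbs catalyst, toluene, 60 °C, ethene removed), returning to the route at 6.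

Step 5. Most likely to go wrong: incomplete regiocontrol in the enolisation. A(1,2) strain between the C10 methyl and the C9 side chain narrows the preference for the tetrasubstituted enol ether, and the wrong C5–C6 isomer at either site would be carried into the key step. Fallback: make the regiochemistry structural. Setting out from 7, kinetic deprotonation (LDA, Me3SiCl, THF, −78 °C) occurs at the unhindered C6 and gives the bis(kinetic silyl enol ether) F2. Saegusa oxidation with Pd(OAc)2 in MeCN gives the bis(enone) F3, in which C6 is vinylic and only C10 can be deprotonated. LiHMDS and 9 then give the bis(dienol carbonate) F4, and the conditions of step 7 give the bis(α'-quaternary enone) F5. Conjugate reduction of the two enones with [(Ph3P)CuH]6, which leaves the allyl groups untouched, returns to the route at 13.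

Step 13. Most likely to go wrong: incomplete trapping of the enolates, through proton transfer before methylation or competing O-methylation, at one of the two sites, leaving a 4-monomethyl ketone in one half. Fallback: separate the alkylation from the reduction. Setting out from 19, deconjugative methylation (KOt-Bu, t-BuOH, MeI) gives the bis(4,4-dimethyl-5-en-3-one) F6. Hydrogenation (H2, Pd/C, EtOAc) from the α face, opposite to the 4β- and 10β-methyl groups, returns to the route at 21.

Step 16. Most likely to go wrong: incomplete methylenation of the two hindered, enolisable C8 ketones, because the basic ylide is partly consumed by enolisation and by the free hydroxyls. Fallback: a non-basic titanium methylene reagent on a protected substrate. Setting out from 23, acetylation (Ac2O, pyridine) gives the diketone diacetate F7. Methylenation with Zn, CH2Br2 and TiCl4 in THF/CH2Cl2, which is selective for ketones over esters, gives α-onocerin diacetate F8. Methanolysis (K2CO3, MeOH) returns to the route at 24.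

## Further compounds

F0 | step 7 | none | none
F1 | step 3 | (3R)-4,4-dimethoxy-2-methyl-3-vinylcyclohexan-1-one, C2 epimers | O=C1C(C)[C@@H](C=C)C(OC)(OC)CC1
F2 | step 5 | 1,2-bis[(1R)-6,6-dimethoxy-2-methyl-3-(trimethylsilyloxy)cyclohex-3-en-1-yl]ethane | C[Si](C)(C)OC=1C(C)[C@@H](CC[C@@H]2C(C)C(O[Si](C)(C)C)=CCC2(OC)OC)C(OC)(OC)CC=1
F3 | step 5 | 1,2-bis[(1R)-6,6-dimethoxy-2-methyl-3-oxocyclohex-4-en-1-yl]ethane | O=C1C(C)[C@@H](CC[C@@H]2C(C)C(=O)C=CC2(OC)OC)C(OC)(OC)C=C1
F4 | step 5 | 1,2-bis[(1R)-3-(allyloxycarbonyloxy)-6,6-dimethoxy-2-methylcyclohexa-2,4-dien-1-yl]ethane | C=CCOC(=O)OC1=C(C)[C@@H](CC[C@@H]2C(C)=C(OC(=O)OCC=C)C=CC2(OC)OC)C(OC)(OC)C=C1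
F5 | step 5 | 1,2-bis[(1R,2R)-2-allyl-6,6-dimethoxy-2-methyl-3-oxocyclohex-4-en-1-yl]ethane | C=CC[C@]1(C)[C@@H](CC[C@@H]2[C@@](C)(CC=C)C(=O)C=CC2(OC)OC)C(OC)(OC)C=CC1=O
F6 | step 13 | 1,2-bis[(1R,8aR)-2,2-dimethoxy-5,5,8a-trimethyl-6-oxo-1,2,3,5,6,7,8,8a-octahydronaphthalen-1-yl]ethane | COC1(OC)CC=C2C(C)(C)C(=O)CC[C@]2(C)[C@H]1CC[C@H]1C(OC)(OC)CC=C2C(C)(C)C(=O)CC[C@]12C
F7 | step 16 | 1,2-bis[(1R,4aR,6S,8aS)-6-acetoxy-5,5,8a-trimethyl-2-oxodecahydronaphthalen-1-yl]ethane | O=C1CC[C@H]2C(C)(C)[C@@H](OC(C)=O)CC[C@]2(C)[C@H]1CC[C@H]1C(=O)CC[C@H]2C(C)(C)[C@@H](OC(C)=O)CC[C@]12C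
F8 | step 16 | α-onocerin diacetate | C=C1CC[C@H]2C(C)(C)[C@@H](OC(C)=O)CC[C@]2(C)[C@H]1CC[C@H]1C(=C)CC[C@H]2C(C)(C)[C@@H](OC(C)=O)CC[C@]12C
A1 | alternative 1 | 14-membered macrocyclic dienyne with the C8≡C14 alkyne, the (E,E)-C9=C11–C12=C13 diene and both ring A units as tert-butyldimethylsilyl ethers | C[C@]12CC[C@H](O[Si](C)(C)C(C)(C)C)C(C)(C)[C@@H]1CCC#CCC[C@H]1C(C)(C)[C@@H](O[Si](C)(C)C(C)(C)C)CC[C@]1(C)/C=C/C=C/2
A2 | alternative 1 | pentacyclic 8(14),11-diene bis(tert-butyldimethylsilyl ether) | C12=C3CC[C@H]4C(C)(C)[C@@H](O[Si](C)(C)C(C)(C)C)CC[C@]4(C)[C@H]3C=C[C@H]1[C@@]1(C)CC[C@H](O[Si](C)(C)C(C)(C)C)C(C)(C)[C@@H]1CC2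
A3 | alternative 2 | dimethyl (4E,10E)-5,10-dimethyl-6,9-dioxotetradeca-4,10-dienedioate | COC(=O)CC/C=C(\C)C(=O)CCC(=O)/C(C)=C/CCC(=O)OC
A4 | alternative 2 | tert-butyldimethyl[(4-methylpenta-1,3-dien-3-yl)oxy]silane | C=CC(O[Si](C)(C)C(C)(C)C)=C(C)C
A5 | alternative 2 | 1,4-diketone diester carrying both A rings as silyl enol ethers | COC(=O)CC[C@H]1C(C)(C)C(O[Si](C)(C)C(C)(C)C)=CC[C@]1(C)C(=O)CCC(=O)[C@@]1(C)CC=C(O[Si](C)(C)C(C)(C)C)C(C)(C)[C@@H]1CCC(=O)OC
A6 | alternative 3 | diethyl 2,5-diacetylhexanedioate | CCOC(=O)C(CCC(C(=O)OCC)C(C)=O)C(C)=O
A7 | alternative 3 | {[(1S)-3-(bromomethyl)-2,2,4-trimethylcyclohex-3-en-1-yl]oxy}(tert-butyl)dimethylsilane | BrCC1=C(C)CC[C@H](O[Si](C)(C)C(C)(C)C)C1(C)C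
A8 | alternative 3 | bis(β-keto ester) carrying both ring A units | CCOC(=O)C(CCC(C(=O)OCC)C(=O)CCC1=C(C)CC[C@H](O[Si](C)(C)C(C)(C)C)C1(C)C)C(=O)CCC1=C(C)CC[C@H](O[Si](C)(C)C(C)(C)C)C1(C)C
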